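1. At 1.5 h I read this flask, epsilon, and must choose what it gets for the next 1.5 h: patience, heat or fresh catalyst.

| flask | substrate | partner | free catalyst | second catalyst | temperature | remark | time |
|---|---|---|---|---|---|---|---|
| epsilon | 1.5 M | 1.05 M | 30 mM | 150 mM | 110 °C | the very flask that is asked about, followed so far |  |
| theta | 1.5 M | 1.05 M | 30 mM | 75 mM | 95 °C | run made earlier |  |
| flask | 1.5 M | 1.05 M | 30 mM | 150 mM | 110 °C |  | 1.5 h |

| epsilon: time / min | epsilon: product / % | theta: time / min | theta: product / % |
|---|---|---|---|
| 5.00 | 8.9 | 1.00 | 0.6 |
| 15.0 | 26.7 | 2.00 | 0.6 |
| 25.0 | 35.1 | 3.00 | 0.5 |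
| 40.0 | 41.4 | 4.00 | 1.8 |
| 50.0 | 43.7 | 6.00 | 2.3 |
| 80.0 | 46.2 | 10.0 | 6.0 |
| 90.0 | 46.5 | 15.0 | 10.2 |

(standard deviation of a reading: 0.3 percentage points)

- amounts and yields of product count idle complex too
- additions bring no volume worth counting
- what was read earlier has a scatter of 0.3 percentage points, one standard deviation
- what may be going on: partner + second catalyst + intermediate -> second catalyst + product; free catalyst -> spent catalyst; free catalyst + product <-> idle complex; substrate + free catalyst <-> free catalyst + intermediate
- "the catalyst" is free catalyst with its forms; second catalyst is a second catalyst

- blue: change nothing and wait 1.5 h more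
- red: at 1.5 h add free catalyst, 100% of the amount charged, then wait 1.5 h
- green: at 1.5 h raise the temperature by 20 K, then wait 1.5 h

- product, in percent of the substrate first charged, at 1.5 h
- the remedy with the largest gain of product, or "none" below 2 percentage points (blue / red / green / none)
- product present, in percent of the substrate first charged, after blue
- product present, in percent of the substrate first charged, after red

2. I begin with the end state. Partner, the limiting reagent, allows 70.0% product in epsilon, but the last reading is 46.5%, less than that ceiling. It rose 0.3 percentage points over the last 10.0 min, which is about the scatter. So epsilon stalls below the ceiling, and I take it that the catalyst has stopped working.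

3. Reading the reacted substrate as product, the last reading gives 0.625. This is the catalyst dose, the natural logarithm of c(substrate) charged over c(substrate) at the stall: the number of e-foldings of substrate that one charge of free catalyst buys before it stops. I assume that, at fixed temperature, it grows in proportion to the catalyst charged.

4. Waiting and heating add no catalyst, so I expect little from either. Adding 100% of the charge buys a second dose, which takes substrate down to 28.6% of its charge. That implies 71.4% reacted, above the partner ceiling, so I choose red and expect its product to be near 70.0% at most.

5. The forecast says 46.7% now (46.2% to 47.1%), 47.1% after blue (46.6% to 48%), and 62% after red (54% to 69%), and it also chooses red. Its red value stands below my ceiling, for it expects red to be “slowed further by low partner and some binding to product”.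

The flask gives 46.7% at 1.5 h, and 47.7% after blue. Red gains the most, 18 points, against 0.96 points for blue and 1 point for green, so the result is red. By 90.0 min spent catalyst stands at >99.9% of the catalyst charged, with substrate at 52.3% of its charge. A second dose on that substrate reaches 28.0% of its charge, which again points past the ceiling, and red gives 65.1%, below that ceiling.

    partner + second catalyst + intermediate → second catalyst + product (k = 0.0108 M⁻² s⁻¹, Ea = 53.0 kJ mol⁻¹)
    free catalyst → spent catalyst (k = 0.00363 s⁻¹, Ea = 111 kJ mol⁻¹)
    free catalyst + product ⇌ idle complex, settled at all times (K = 0.490 M⁻¹, ΔH = −15.0 kJ mol⁻¹)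
    substrate + free catalyst ⇌ free catalyst + intermediate (K = 7.50, k = 0.0815 M⁻¹ s⁻¹, Ea = 50.0 kJ mol⁻¹, ΔH = −3.00 kJ mol⁻¹)
    (constants at 110 °C)

For the neighbour with 0.051 M of free catalyst, the scaled dose is 1.06, which leaves 34.6% substrate. That neighbour computes to 34.5% substrate, with 60.3% product and 5.15% intermediate.

The data stem from a simulated flask for substances that don't exist, and the scatter is random.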